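**Assumption:** read from the SMILES, the target is (2S,3R)-trans in one flavanone unit (unit 1) and (2''S,3''S)-cis in the other (unit 2). I take (S)-DTBM-SEGPHOS to be the ligand antipode that gives 2S. If the sense proves opposite, use the (R) antipode.

## Retrosynthetic overview
1. The target comes from its 5,5'',7,7''-tetrabenzyl ether by neutral hydrogenolysis.
2. Key disconnection: the C3–C3'' bond together with the C2''–H bond. A flavanon-3-yl radical (from a 3-bromide) adds to C3'' of an intact flavone, and H-atom transfer to C2'' follows. This one step sets C3, C3'' and C2''.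
3. Both partners come from one flavone, di-O-benzylacacetin. The bromide is made from it by asymmetric CuH conjugate reduction and bromination, which sets C2.
4. Ring C is made once, before the coupling, by thermal condensation of phloroglucinol with an aroylacetate. Rings A and B are bought as arenes, and no ring is formed after that.
5. Phloroglucinol comes from resorcinol by C–H borylation/oxidation. The aroylacetate comes from anisole and methyl malonyl chloride by Friedel–Crafts acylation.

## Route

**Step 1**
Reactants: 1 resorcinol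
Product: 3 phloroglucinol, via triborylated resorcinol 2 (not isolated)
Conditions: pinacolborane (4 equiv), [Ir(OMe)(cod)]2 (1.5 mol %), dtbpy (3 mol %), THF, 80 °C, 16 h; evaporate; 2KHSO5·KHSO4·K2SO4, acetone/H2O, rt, 10 min; NaHSO3 quench
Reagents that add atoms: potassium peroxymonosulfate KHSO5, [K+].[O-]S(=O)(=O)OO
Why: Pinacolborane first masks both OH groups as O-boryl ethers, the sterically governed iridium-catalysed aromatic C–H borylation then takes C5 (the only C–H with no ortho substituent), and peroxymonosulfate converts C–B into C–OH while water frees the phenols (one-pot C–H borylation/oxidation; no stereocentre).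

**Step 2**
Reactants: 4 anisole; 5 methyl malonyl chloride (methyl 3-chloro-3-oxopropanoate)
Product: 6 methyl 3-(4-methoxyphenyl)-3-oxopropanoate
Conditions: AlCl3 (2.2 equiv), CH2Cl2, 0 °C to rt; cold aq. HCl work-up
Reagents that add atoms: none
Why: Friedel–Crafts acylation of the activated arene occurs para to OMe, and the keto ester product is deactivated as its aluminium chelate so it is not acylated again (no stereocentre).

**Step 3**
Reactants: 3 phloroglucinol; 6 methyl 3-(4-methoxyphenyl)-3-oxopropanoate
Product: 7 acacetin (5,7-dihydroxy-2-(4-methoxyphenyl)-4H-chromen-4-one)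
Conditions: neat, 240 °C (microwave or sand bath), 10 min; triturate with aq. NaHCO3/EtOH
Reagents that add atoms: none
Why: In this Mentzer-type thermal pyrone synthesis, loss of methanol gives an aroylketene that C-acylates the threefold-symmetric phenol (so only one regioisomer is possible), and cyclodehydration closes ring C (no stereocentre).

**Step 4**
Reactants: 7 acacetin
Product: 8 5,7-bis(benzyloxy)-2-(4-methoxyphenyl)-4H-chromen-4-one
Conditions: BnBr (3 equiv), K2CO3 (4 equiv), DMF, 80 °C
Reagents that add atoms: benzyl bromide, BrCc1ccccc1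
Why: Williamson etherification at 80 °C also alkylates the chelated 5-OH, and benzyl is chosen because it survives silane, NBS and radical conditions and is removed under neutral conditions at the end.

**Step 5** (run on about one fifth of 8)
Reactants: 8 5,7-bis(benzyloxy)-2-(4-methoxyphenyl)-4H-chromen-4-one
Product: 10 (2R,3R)-5,7-bis(benzyloxy)-3-bromo-2-(4-methoxyphenyl)chroman-4-one (trans), via diphenylsilyl enol ether 9 (not isolated)
Conditions: Cu(OAc)2·H2O (3 mol %), (S)-DTBM-SEGPHOS (3.3 mol %), Ph2SiH2 (1.3 equiv), toluene, 0 °C to rt, no alcohol additive; then THF, NBS (1.1 equiv), –78 °C; pH 7 buffer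
Reagents that add atoms: N-bromosuccinimide, O=C1CCC(=O)N1Br
Why: Asymmetric copper hydride conjugate reduction (1,4-hydrosilylation) delivers hydride to C2 under ligand control and stores the enolate as silyl enol ether (2S)-9, which blocks over-reduction, and NBS then brominates C3 anti to the aryl group faster than it attacks ring A (the C2 label changes to R only because Br raises the rank of C3, and the C3 configuration is erased in step 6).

**Step 6** (key step)
Reactants: 10 (2R,3R)-3-bromoflavanone dibenzyl ether; 8 5,7-bis(benzyloxy)-2-(4-methoxyphenyl)-4H-chromen-4-one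
Product: 13 (2S,3R,2''S,3''S)-5,5'',7,7''-tetrakis(benzyloxy)-4',4'''-dimethoxy-3,3''-biflavanone, via flavanon-3-yl radical 11 (not isolated), via C2'' benzylic radical 12 (not isolated)
Conditions: 8 (4 equiv, 0.5 M; excess recovered), Ru(bpy)3(PF6)2 (1 mol %), Hantzsch ester (diethyl 2,6-dimethyl-1,4-dihydropyridine-3,5-dicarboxylate, 1.5 equiv, solid, in portions), NaHCO3 (2 equiv), CH2Cl2/MeCN 1:1, 450 nm LEDs, 0 °C; 10 added by syringe pump over 10 h; chromatography
Reagents that add atoms: none
Why: Proposed new method: the photoreduced ruthenium complex cleaves the C–Br bond to the electrophilic α-keto radical 11, which adds anti to its C2 aryl group (3R, trans) to C3'' of the flavone, the nucleophilic α-carbon of the vinylogous ester and the terminus that gives the anisyl- and oxygen-stabilised radical 12; an open staggered transition state that places H/H, C4/C4'' (opposed carbonyl dipoles) and C2/C2'' antiperiplanar favours 3''S, and the bulky Hantzsch ester (or its radical cation) then transfers H to C2'' on the face opposite the pseudoaxial C3'' substituent, giving the kinetic 2'',3''-cis unit (2''S); the closest known reaction types are photoredox reductive Giese-type hydroalkylation of styrenes and enol ethers with α-bromocarbonyl compounds and radical C3 functionalisation of flavones.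

**Step 7**
Reactants: 13 tetrabenzyl ether
Product: 14 (2S,3R,2''S,3''S)-5,5'',7,7''-tetrahydroxy-4',4'''-dimethoxy-3,3''-biflavanone (target)
Conditions: H2 (1 atm), 10% Pd/C, EtOAc/MeOH 1:1, rt; stop after uptake of 4 equiv H2
Reagents that add atoms: none
Why: Catalytic hydrogenolysis of the four aryl benzyl ethers is neutral, so neither enolisation at C3/C3'' nor retro-oxa-Michael opening at C2/C2'' can scramble the trans/cis pattern, and the aryl methyl ethers are untouched.

## Compound list
1 | resorcinol | Oc1cccc(O)c1 | starting material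
2 | 2-[3,5-bis(pinacolboryloxy)phenyl]-4,4,5,5-tetramethyl-1,3,2-dioxaborolane | CC1(C)OB(Oc2cc(OB3OC(C)(C)C(C)(C)O3)cc(B3OC(C)(C)C(C)(C)O3)c2)OC1(C)C | intermediate
3 | phloroglucinol | Oc1cc(O)cc(O)c1 | intermediate
4 | anisole | COc1ccccc1 | starting material
5 | methyl malonyl chloride | COC(=O)CC(=O)Cl | starting material
6 | methyl 3-(4-methoxyphenyl)-3-oxopropanoate | COC(=O)CC(=O)c1ccc(OC)cc1 | intermediate
7 | acacetin | COc1ccc(-c2cc(=O)c3c(O)cc(O)cc3o2)cc1 | intermediate
8 | 5,7-bis(benzyloxy)-2-(4-methoxyphenyl)-4H-chromen-4-one | COc1ccc(-c2cc(=O)c3c(OCc4ccccc4)cc(OCc4ccccc4)cc3o2)cc1 | intermediate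
9 | (2S)-5,7-bis(benzyloxy)-4-(diphenylsilyloxy)-2-(4-methoxyphenyl)-2H-chromene | COc1ccc([C@H]2Oc3cc(OCc4ccccc4)cc(OCc4ccccc4)c3C(O[SiH](c3ccccc3)c3ccccc3)=C2)cc1 | intermediate
10 | (2R,3R)-5,7-bis(benzyloxy)-3-bromo-2-(4-methoxyphenyl)chroman-4-one | COc1ccc([C@H]2Oc3cc(OCc4ccccc4)cc(OCc4ccccc4)c3C(=O)[C@@H]2Br)cc1 | intermediate
11 | (2S)-5,7-bis(benzyloxy)-2-(4-methoxyphenyl)-4-oxochroman-3-yl radical | COc1ccc([C@H]2Oc3cc(OCc4ccccc4)cc(OCc4ccccc4)c3C(=O)[CH]2)cc1 | intermediate
12 | (2S,3R,3''S) adduct radical centred on C2'' | COc1ccc([C@H]2Oc3cc(OCc4ccccc4)cc(OCc4ccccc4)c3C(=O)[C@@H]2[C@@H]2C(=O)c3c(OCc4ccccc4)cc(OCc4ccccc4)cc3O[C]2c2ccc(OC)cc2)cc1 | intermediate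
13 | (2S,3R,2''S,3''S)-5,5'',7,7''-tetrakis(benzyloxy)-4',4'''-dimethoxy-3,3''-biflavanone | COc1ccc([C@H]2Oc3cc(OCc4ccccc4)cc(OCc4ccccc4)c3C(=O)[C@@H]2[C@@H]2C(=O)c3c(OCc4ccccc4)cc(OCc4ccccc4)cc3O[C@@H]2c2ccc(OC)cc2)cc1 | intermediate
14 | (2S,3R,2''S,3''S)-5,5'',7,7''-tetrahydroxy-4',4'''-dimethoxy-3,3''-biflavanone | COc1ccc([C@H]2Oc3cc(O)cc(O)c3C(=O)[C@@H]2[C@@H]2C(=O)c3c(O)cc(O)cc3O[C@@H]2c2ccc(OC)cc2)cc1 | target

## Summary
Total step count: 7.
Longest linear sequence: 6 (steps 1, 3, 4, 5, 6, 7).

## Three steps most likely to fail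

**Step 6.**
- Radical 11 may be reduced to the flavanone before it adds to 8.
- Radical 12 may abstract Br or be oxidised, then lose H3'' to give a 3-substituted flavone.
- The 3''S/3''R ratio may be modest.
- Radical 11 may open reversibly by C2–O scission and erode the ee. The low temperature and the high concentration of 8 are chosen to suppress this.

The fallback sets out from 9 (made from 8 as in step 5, NBS omitted) and 10, and returns at 13. Irradiate 10 with 9 and Ru(bpy)3(PF6)2 without any H donor. Radical 11 adds to the silyl enol ether, and the α-silyloxy radical is oxidised in the chain and loses silicon. Each new centre is set anti to its own aryl group, so this gives the C2-symmetric trans,trans dimer (2S,3R,2''S,3''R)-tetrabenzyl ether F1. One equivalent of KN(SiMe3)2 in THF at –78 °C then gives the potassium mono-enolate F2; either ketone gives the same species. A quench with 2,6-di-tert-butyl-4-methylphenol protonates C3'' anti to the C2'' aryl group. This inverts that one centre to the cis arrangement of 13.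

**Step 5.** The electron-rich flavone may react slowly or with low ee, and NBS may touch ring A. The fallback sets out from 8 and returns at 10.
- Asymmetric hydrogenation uses Ru(cod)(2-methylallyl)2, the chiral N-heterocyclic carbene from SINpEt·HBF4 and KOt-Bu (antipode chosen for 2S), and H2 at 100 bar. It gives (2S)-5,7-bis(benzyloxy)-2-(4-methoxyphenyl)chroman-4-ol F3 as a C4 epimer mixture, which does not matter.
- Dess–Martin oxidation gives (2S)-5,7-bis(benzyloxy)-2-(4-methoxyphenyl)chroman-4-one F4.
- TMSOTf/Et3N gives the trimethylsilyl enol ether F5, and NBS at –78 °C gives 10.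

**Step 1.** The O-boryl groups may steer some borylation ortho, and phloroglucinol may be over-oxidised. The fallback sets out from 1 and 6, returns at 7, and bypasses 3. It installs the third oxygen last, by ketone-directed C–H oxygenation.
- Heat 1 with 6 neat at 240 °C to give 7-hydroxy-2-(4-methoxyphenyl)-4H-chromen-4-one F6.
- In TFA/TFAA this is carried as its 7-trifluoroacetate F7.
- [RuCl2(p-cymene)]2 with PhI(OCOCF3)2 at 80 °C oxygenates the peri C5–H to give the 5,7-bis(trifluoroacetate) F8.
- Aqueous work-up hydrolyses F8 to 7.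

## Further compounds
F1 | step 6 | (2S,3R,2''S,3''R)-5,5'',7,7''-tetrakis(benzyloxy)-4',4'''-dimethoxy-3,3''-biflavanone | COc1ccc([C@H]2Oc3cc(OCc4ccccc4)cc(OCc4ccccc4)c3C(=O)[C@@H]2[C@H]2C(=O)c3c(OCc4ccccc4)cc(OCc4ccccc4)cc3O[C@@H]2c2ccc(OC)cc2)cc1
F2 | step 6 | potassium mono-enolate of F1 | [K+].COc1ccc([C@H]2Oc3cc(OCc4ccccc4)cc(OCc4ccccc4)c3C(=O)[C@@H]2C2=C([O-])c3c(OCc4ccccc4)cc(OCc4ccccc4)cc3O[C@@H]2c2ccc(OC)cc2)cc1
F3 | step 5 | (2S)-5,7-bis(benzyloxy)-2-(4-methoxyphenyl)chroman-4-ol (C4 epimers) | COc1ccc([C@H]2Oc3cc(OCc4ccccc4)cc(OCc4ccccc4)c3C(O)C2)cc1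
F4 | step 5 | (2S)-5,7-bis(benzyloxy)-2-(4-methoxyphenyl)chroman-4-one | COc1ccc([C@H]2Oc3cc(OCc4ccccc4)cc(OCc4ccccc4)c3C(=O)C2)cc1
F5 | step 5 | (2S)-5,7-bis(benzyloxy)-2-(4-methoxyphenyl)-4-(trimethylsilyloxy)-2H-chromene | COc1ccc([C@H]2Oc3cc(OCc4ccccc4)cc(OCc4ccccc4)c3C(O[Si](C)(C)C)=C2)cc1
F6 | step 1 | 7-hydroxy-2-(4-methoxyphenyl)-4H-chromen-4-one | COc1ccc(-c2cc(=O)c3ccc(O)cc3o2)cc1
F7 | step 1 | 2-(4-methoxyphenyl)-4-oxo-4H-chromen-7-yl trifluoroacetate | COc1ccc(-c2cc(=O)c3ccc(OC(=O)C(F)(F)F)cc3o2)cc1
F8 | step 1 | 2-(4-methoxyphenyl)-4-oxo-4H-chromene-5,7-diyl bis(trifluoroacetate) | COc1ccc(-c2cc(=O)c3c(OC(=O)C(F)(F)F)cc(OC(=O)C(F)(F)F)cc3o2)cc1
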